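**Plan**
- Feature: ring A is a 2-alkylresorcinol. O5 and O7 flank the prenyl-bearing C6, C8 carries H, and the ring is fused to the 4-pyranone ring C at C4a–C8a. A ketene placed on C8a and a 1-siloxyalkyne deliver exactly this pattern.
- Retrosynthesis: after removal of O5–CH3, O7–Si and the two MOM groups, ring A is cut at C8–C8a, C7–C8, C5–C6 and C4a–C5. This gives a 2-diazoacetyl-5-aryl-4-pyranone and a prenyl-substituted triisopropylsiloxyalkyne. The pyranone is cut at C3–C1' (Suzuki) to kojic acid 5-triflate and a bis-MOM resorcinyl boronate.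
- Forward: ring B is joined to the preformed ring C, the CH2OH arm is taken to CO2H and then to COCHN2, and ring A is built last in one operation (Wolff shift, [2+2], 4π opening, 6π closure).
- The cascade leaves O5 free and O7 silylated, so methylation can only occur at O5; acid and then fluoride unmask the three phenols.
- Stereochemistry: the target has no stereocentre and no stereogenic double bond; all control is regiochemical and comes from the polarity of the siloxyalkyne.

Key step: step 9

Remark: ethynylmagnesium bromide and (trimethylsilyl)diazomethane are taken as commercial solutions; transient sp3 centres formed in the cascade are racemic and are erased on aromatisation.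

**Step 1**
Reactants: 1 4-bromoresorcinol
Product: 2 1-bromo-2,4-bis(methoxymethoxy)benzene
Conditions: MOMCl, i-Pr2NEt, CH2Cl2, 0 °C to rt
Reagents that add atoms: chloromethyl methyl ether, COCCl
Why: Base-mediated O-alkylation of both phenols (acetal ether formation) should give the bis-MOM ether, which tolerates organolithium, palladium and basic steps and is removed by mild acid at the end.

**Step 2**
Reactants: 2 1-bromo-2,4-bis(methoxymethoxy)benzene
Product: 4 2-[2,4-bis(methoxymethoxy)phenyl]-4,4,5,5-tetramethyl-1,3,2-dioxaborolane, via aryllithium 3 (not isolated)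
Conditions: n-BuLi, THF, −78 °C; i-PrOBpin, −78 °C to rt; aq. NH4Cl
Reagents that add atoms: 2-isopropoxy-4,4,5,5-tetramethyl-1,3,2-dioxaborolane, CC(C)OB1OC(C)(C)C(C)(C)O1
Why: Bromine–lithium exchange is faster than ortho-metalation at −78 °C, and borylation of the aryllithium with the isopropoxy dioxaborolane should give the chromatographable pinacol boronate.

**Step 3**
Reactants: 5 kojic acid
Product: 6 6-(hydroxymethyl)-4-oxo-4H-pyran-3-yl trifluoromethanesulfonate
Conditions: PhNTf2, Et3N, DMF, 0 °C to rt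
Reagents that add atoms: N-phenylbis(trifluoromethanesulfonimide), O=S(=O)(N(c1ccccc1)S(=O)(=O)C(F)(F)F)C(F)(F)F
Why: Chemoselective O-sulfonylation: the acidic enolic 5-OH is deprotonated by the amine and triflated by the mild triflimide, whereas the neutral primary alcohol should not react with this reagent.

**Step 4**
Reactants: 6 6-(hydroxymethyl)-4-oxo-4H-pyran-3-yl trifluoromethanesulfonate; 4 2-[2,4-bis(methoxymethoxy)phenyl]-4,4,5,5-tetramethyl-1,3,2-dioxaborolane
Product: 7 5-[2,4-bis(methoxymethoxy)phenyl]-2-(hydroxymethyl)-4H-pyran-4-one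
Conditions: Pd(dppf)Cl2 (5 mol %), K3PO4, 1,4-dioxane/H2O (9:1), 70 °C
Reagents that add atoms: none
Why: Suzuki–Miyaura coupling at the electron-poor pyranone C–OTf bond, of the kind established for 5-triflyloxy-4-pyranones, should join ring B to ring C with the free alcohol and the MOM ethers as spectators.

**Step 5**
Reactants: 7 5-[2,4-bis(methoxymethoxy)phenyl]-2-(hydroxymethyl)-4H-pyran-4-one
Product: 9 5-[2,4-bis(methoxymethoxy)phenyl]-4-oxo-4H-pyran-2-carboxylic acid, via aldehyde 8 (not isolated)
Conditions: TEMPO (20 mol %), PhI(OAc)2 (2.2 equiv), MeCN/H2O (1:1), rt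
Reagents that add atoms: water, O
Why: Oxoammonium (TEMPO/PhI(OAc)2) oxidation in aqueous acetonitrile takes a primary alcohol through the readily hydrated electron-poor aldehyde to the acid under nearly neutral conditions that the MOM acetals and the base-sensitive pyranone should survive.

**Step 6**
Reactants: 9 5-[2,4-bis(methoxymethoxy)phenyl]-4-oxo-4H-pyran-2-carboxylic acid; 10 (trimethylsilyl)diazomethane
Product: 12 2-(diazoacetyl)-5-[2,4-bis(methoxymethoxy)phenyl]-4H-pyran-4-one, via mixed anhydride 11 (not isolated)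
Conditions: ClCO2Et, Et3N, THF, −15 °C; then 10 (2 M in hexanes), MeCN, 0 °C to rt
Reagents that add atoms: none
Why: C-acylation of the silyl diazomethane by a mixed carbonic anhydride (the diazoketone stage of the Arndt–Eistert sequence) avoids HCl and so spares the MOM ethers, and the silyl group is lost from carbon in the flask and on aqueous work-up.

**Step 7**
Reactants: 13 prenyl bromide; 14 ethynylmagnesium bromide
Product: 15 5-methylhex-4-en-1-yne
Conditions: CuCl (5 mol %), THF, 0 °C to 45 °C
Reagents that add atoms: none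
Why: Copper-catalysed coupling of an alkynyl Grignard reagent with an allylic bromide should occur at the unhindered primary carbon (SN2 sense) to give the skipped enyne, which is isolated by careful fractional distillation because it is volatile.

**Step 8**
Reactants: 15 5-methylhex-4-en-1-yne
Product: 18 triisopropyl[(5-methylhex-4-en-1-yn-1-yl)oxy]silane, via lithium acetylide 16 (not isolated), via lithium ynolate 17 (not isolated)
Conditions: n-BuLi, THF, −78 °C; t-BuOOLi (from t-BuOOH and LiN(SiMe3)2), −78 to 0 °C; TIPSOTf, −78 to 0 °C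
Reagents that add atoms: tert-butyl hydroperoxide, CC(C)(C)OO; triisopropylsilyl trifluoromethanesulfonate, CC(C)[Si](OS(=O)(=O)C(F)(F)F)(C(C)C)C(C)C
Why: Electrophilic oxygenation of the lithium acetylide by the lithium alkyl peroxide gives the ynolate, and the bulky silyl triflate should silylate it on oxygen (ynolate O-silylation) to give the siloxyalkyne.

**Step 9**
Reactants: 12 2-(diazoacetyl)-5-[2,4-bis(methoxymethoxy)phenyl]-4H-pyran-4-one; 18 triisopropyl[(5-methylhex-4-en-1-yn-1-yl)oxy]silane
Product: 23 3-[2,4-bis(methoxymethoxy)phenyl]-5-hydroxy-6-(3-methylbut-2-en-1-yl)-7-[(triisopropylsilyl)oxy]-4H-chromen-4-one, via pyranonylketene 19 (not isolated), via cyclobutenone 20 (not isolated), via dienylketene 21 (not isolated), via dienone tautomer 22 (not isolated)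
Conditions: hν (365 nm LED), 18 (1.5 equiv), ClCH2CH2Cl, rt; then 80 °C
Reagents that add atoms: none
Why: Light expels N2 and the pyranonyl group migrates from the acyl carbon to the carbene carbon (Wolff rearrangement, making C8–C8a), and ketene 19 then takes up the electron-rich ynol ether across its C=C in a [2+2] cycloaddition (C5–C6 and C7–C8) in which the alkyne carbon beta to oxygen bonds to the ketene carbonyl carbon. On heating, cyclobutenone 20 opens reversibly by 4π electrocyclic cleavage to dienylketene 21, whose isomer with the pyranone cis to the ketene closes the six-membered ring A by thermal 6π disrotatory electrocyclisation between the ketene carbon and C4a (C4a–C5); enolisation of dienone 22 then aromatises the ring to the hydrogen-bonded 5-phenol. The closest known reaction type is the Danheiser benzannulation of aryl, heteroaryl and alkenyl α-diazoketones with triisopropylsiloxyalkynes, which gives 2-alkyl-3-siloxyphenols of this pattern. No stereocentre is created. Regioselectivity rests on the polarity of the ynol ether (prenyl carbon to C5, oxygenated carbon to C8) and on C4a being the only carbon neighbour of C8a available for closure; chemoselectivity rests on the far higher reactivity of the siloxyalkyne towards the ketene compared with the trisubstituted prenyl alkene. Light of 365 nm should be absorbed mainly by the diazoketone and spare the pyranone and isoflavone chromophores, and the chelated 5-OH of the product is a poor nucleophile towards ketene 19.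

**Step 10**
Reactants: 23 3-[2,4-bis(methoxymethoxy)phenyl]-5-hydroxy-6-(3-methylbut-2-en-1-yl)-7-[(triisopropylsilyl)oxy]-4H-chromen-4-one
Product: 24 3-[2,4-bis(methoxymethoxy)phenyl]-5-methoxy-6-(3-methylbut-2-en-1-yl)-7-[(triisopropylsilyl)oxy]-4H-chromen-4-one
Conditions: MeI, K2CO3, acetone, 55 °C (sealed tube)
Reagents that add atoms: iodomethane, CI
Why: Williamson O-methylation under anhydrous carbonate conditions should alkylate the only free hydroxyl, the chelated 5-OH, while the hindered aryl silyl ether and the MOM ethers persist.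

**Step 11**
Reactants: 24 3-[2,4-bis(methoxymethoxy)phenyl]-5-methoxy-6-(3-methylbut-2-en-1-yl)-7-[(triisopropylsilyl)oxy]-4H-chromen-4-one
Product: 25 3-(2,4-dihydroxyphenyl)-5-methoxy-6-(3-methylbut-2-en-1-yl)-7-[(triisopropylsilyl)oxy]-4H-chromen-4-one
Conditions: HCl (3 M aq.), MeOH, 40 °C
Reagents that add atoms: none
Why: Acid-catalysed acetal exchange with methanol should cleave both MOM ethers while O7 is still silylated, so that no free phenol sits next to the prenyl group to cyclise to a chroman (premature loss of the silyl group would only give 26).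

**Step 12**
Reactants: 25 3-(2,4-dihydroxyphenyl)-5-methoxy-6-(3-methylbut-2-en-1-yl)-7-[(triisopropylsilyl)oxy]-4H-chromen-4-one
Product: 26 3-(2,4-dihydroxyphenyl)-7-hydroxy-5-methoxy-6-(3-methylbut-2-en-1-yl)-4H-chromen-4-one
Conditions: TBAF, AcOH, THF, 0 °C to rt
Reagents that add atoms: none
Why: Fluoride-induced cleavage of the aryl Si–O bond (desilylation), buffered with acetic acid to protect the isoflavone from base, should release the 7-OH and give the target.

**Compound list**
1 | 4-bromoresorcinol | Oc1ccc(Br)c(O)c1 | starting material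
2 | 1-bromo-2,4-bis(methoxymethoxy)benzene | COCOc1ccc(Br)c(OCOC)c1 | intermediate
3 | [2,4-bis(methoxymethoxy)phenyl]lithium | [Li]c1ccc(OCOC)cc1OCOC | intermediate
4 | 2-[2,4-bis(methoxymethoxy)phenyl]-4,4,5,5-tetramethyl-1,3,2-dioxaborolane | COCOc1ccc(B2OC(C)(C)C(C)(C)O2)c(OCOC)c1 | intermediate
5 | kojic acid (5-hydroxy-2-(hydroxymethyl)-4H-pyran-4-one) | OCc1cc(=O)c(O)co1 | starting material
6 | 6-(hydroxymethyl)-4-oxo-4H-pyran-3-yl trifluoromethanesulfonate | OCc1cc(=O)c(OS(=O)(=O)C(F)(F)F)co1 | intermediate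
7 | 5-[2,4-bis(methoxymethoxy)phenyl]-2-(hydroxymethyl)-4H-pyran-4-one | OCc1cc(=O)c(-c2ccc(OCOC)cc2OCOC)co1 | intermediate
8 | 5-[2,4-bis(methoxymethoxy)phenyl]-4-oxo-4H-pyran-2-carbaldehyde | O=Cc1cc(=O)c(-c2ccc(OCOC)cc2OCOC)co1 | intermediate
9 | 5-[2,4-bis(methoxymethoxy)phenyl]-4-oxo-4H-pyran-2-carboxylic acid | OC(=O)c1cc(=O)c(-c2ccc(OCOC)cc2OCOC)co1 | intermediate
10 | (trimethylsilyl)diazomethane | C[Si](C)(C)C=[N+]=[N-] | starting material
11 | 5-[2,4-bis(methoxymethoxy)phenyl]-4-oxo-4H-pyran-2-carboxylic ethyl carbonic anhydride | CCOC(=O)OC(=O)c1cc(=O)c(-c2ccc(OCOC)cc2OCOC)co1 | intermediate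
12 | 2-(diazoacetyl)-5-[2,4-bis(methoxymethoxy)phenyl]-4H-pyran-4-one | [N-]=[N+]=CC(=O)c1cc(=O)c(-c2ccc(OCOC)cc2OCOC)co1 | intermediate
13 | prenyl bromide (1-bromo-3-methylbut-2-ene) | CC(C)=CCBr | starting material
14 | ethynylmagnesium bromide | C#C[Mg]Br | starting material
15 | 5-methylhex-4-en-1-yne | CC(C)=CCC#C | intermediate
16 | (5-methylhex-4-en-1-yn-1-yl)lithium | CC(C)=CCC#C[Li] | intermediate
17 | lithium 5-methylhex-4-en-1-yn-1-olate | CC(C)=CCC#CO[Li] | intermediate
18 | triisopropyl[(5-methylhex-4-en-1-yn-1-yl)oxy]silane | CC(C)=CCC#CO[Si](C(C)C)(C(C)C)C(C)C | intermediate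
19 | 5-[2,4-bis(methoxymethoxy)phenyl]-2-(2-oxoethenyl)-4H-pyran-4-one | O=C=Cc1cc(=O)c(-c2ccc(OCOC)cc2OCOC)co1 | intermediate
20 | 4-{5-[2,4-bis(methoxymethoxy)phenyl]-4-oxo-4H-pyran-2-yl}-2-(3-methylbut-2-en-1-yl)-3-[(triisopropylsilyl)oxy]cyclobut-2-en-1-one (racemic) | O=C1C(CC=C(C)C)=C(O[Si](C(C)C)(C(C)C)C(C)C)C1c1cc(=O)c(-c2ccc(OCOC)cc2OCOC)co1 | intermediate
21 | 5-[2,4-bis(methoxymethoxy)phenyl]-2-{3-(3-methylbut-2-en-1-yl)-4-oxo-2-[(triisopropylsilyl)oxy]buta-1,3-dien-1-yl}-4H-pyran-4-one, pyranone and ketene carbon cis across the enol ether C=C | O=C=C(CC=C(C)C)/C(O[Si](C(C)C)(C(C)C)C(C)C)=C\c1cc(=O)c(-c2ccc(OCOC)cc2OCOC)co1 | intermediate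
22 | 3-[2,4-bis(methoxymethoxy)phenyl]-6-(3-methylbut-2-en-1-yl)-7-[(triisopropylsilyl)oxy]-4H-chromene-4,5(4aH)-dione (racemic at C4a) | O=C1C(CC=C(C)C)=C(O[Si](C(C)C)(C(C)C)C(C)C)C=C2OC=C(c3ccc(OCOC)cc3OCOC)C(=O)C12 | intermediate
23 | 3-[2,4-bis(methoxymethoxy)phenyl]-5-hydroxy-6-(3-methylbut-2-en-1-yl)-7-[(triisopropylsilyl)oxy]-4H-chromen-4-one | Oc1c(CC=C(C)C)c(O[Si](C(C)C)(C(C)C)C(C)C)cc2occ(-c3ccc(OCOC)cc3OCOC)c(=O)c12 | intermediate
24 | 3-[2,4-bis(methoxymethoxy)phenyl]-5-methoxy-6-(3-methylbut-2-en-1-yl)-7-[(triisopropylsilyl)oxy]-4H-chromen-4-one | COc1c(CC=C(C)C)c(O[Si](C(C)C)(C(C)C)C(C)C)cc2occ(-c3ccc(OCOC)cc3OCOC)c(=O)c12 | intermediate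
25 | 3-(2,4-dihydroxyphenyl)-5-methoxy-6-(3-methylbut-2-en-1-yl)-7-[(triisopropylsilyl)oxy]-4H-chromen-4-one | COc1c(CC=C(C)C)c(O[Si](C(C)C)(C(C)C)C(C)C)cc2occ(-c3ccc(O)cc3O)c(=O)c12 | intermediate
26 | 3-(2,4-dihydroxyphenyl)-7-hydroxy-5-methoxy-6-(3-methylbut-2-en-1-yl)-4H-chromen-4-one | COc1c(CC=C(C)C)c(O)cc2occ(-c3ccc(O)cc3O)c(=O)c12 | target

**Totals**
Total step count: 12.
Longest linear sequence: 9 steps (steps 1, 2, 4, 5, 6, 9, 10, 11, 12, from 4-bromoresorcinol).

**Steps most likely to fail**

Step 9. What may go wrong: the pyranone and the isoflavone that builds up compete for the light, so the diazoketone is consumed by side photoreactions before the ketene meets the alkyne. Alternatively, the ketene acylates the product phenol faster than it adds to the alkyne. The fallback sets out from 12 and makes the same ketene without light in the annulation flask. PhCO2Ag with Et3N in THF/H2O in the dark (Arndt–Eistert homologation) should convert 12 into [5-(2,4-bis(methoxymethoxy)phenyl)-4-oxo-4H-pyran-2-yl]acetic acid F1. 1-Chloro-N,N,2-trimethylprop-1-en-1-amine in CH2Cl2 at 0 °C should then give, under neutral conditions, [5-(2,4-bis(methoxymethoxy)phenyl)-4-oxo-4H-pyran-2-yl]acetyl chloride F2. Slow addition of Et3N to F2 and 18 in toluene at rt generates ketene 19 by dehydrochlorination in the presence of the alkyne, so that it is trapped as cyclobutenone 20. Heating at 80 °C completes the 4π/6π sequence, and the route is rejoined at 23.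

Step 6. What may go wrong: the diazoalkane adds as a 1,3-dipole to the electron-poor C=C of the acylated pyranone, or acylation by the hindered silyl reagent is slow and the anhydride decomposes. The fallback sets out from 9 and installs the diazo group by diazo transfer instead of acylation. Coupling of 9 with MeNH(OMe)·HCl (EDC·HCl, N-methylmorpholine, CH2Cl2) should give 5-[2,4-bis(methoxymethoxy)phenyl]-N-methoxy-N-methyl-4-oxo-4H-pyran-2-carboxamide F3. MeMgBr in THF at −78 °C should then give 2-acetyl-5-[2,4-bis(methoxymethoxy)phenyl]-4H-pyran-4-one F4. Enolisation with LiN(SiMe3)2 at −78 °C and trapping with CF3CO2CH2CF3 gives 1-{5-[2,4-bis(methoxymethoxy)phenyl]-4-oxo-4H-pyran-2-yl}-4,4,4-trifluorobutane-1,3-dione F5. Treatment of F5 with MsN3, Et3N and H2O in MeCN at rt (detrifluoroacetylative diazo transfer) delivers the diazoketone, and the route is rejoined at 12.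

Step 10. What may go wrong: the hydrogen-bonded 5-hydroxyl, flanked by the prenyl group, is alkylated slowly, and under prolonged basic conditions the silyl ether is lost so that O7 is methylated as well. The fallback sets out from 23 and exchanges the silyl group for a base-stable acetal before methylation. TBAF/AcOH in THF should give 3-[2,4-bis(methoxymethoxy)phenyl]-5,7-dihydroxy-6-(3-methylbut-2-en-1-yl)-4H-chromen-4-one F6. MOMCl and i-Pr2NEt in CH2Cl2 protect only the non-chelated 7-OH, giving 3-[2,4-bis(methoxymethoxy)phenyl]-5-hydroxy-7-(methoxymethoxy)-6-(3-methylbut-2-en-1-yl)-4H-chromen-4-one F7. Forcing methylation (Me2SO4, K2CO3, acetone, reflux) is then safe and gives 3-[2,4-bis(methoxymethoxy)phenyl]-5-methoxy-7-(methoxymethoxy)-6-(3-methylbut-2-en-1-yl)-4H-chromen-4-one F8. A single treatment with HCl in MeOH at 40 °C removes all three MOM groups, and the route is rejoined at 26.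

**Further compounds**
F1 | step 9 | [5-(2,4-bis(methoxymethoxy)phenyl)-4-oxo-4H-pyran-2-yl]acetic acid | OC(=O)Cc1cc(=O)c(-c2ccc(OCOC)cc2OCOC)co1
F2 | step 9 | [5-(2,4-bis(methoxymethoxy)phenyl)-4-oxo-4H-pyran-2-yl]acetyl chloride | ClC(=O)Cc1cc(=O)c(-c2ccc(OCOC)cc2OCOC)co1
F3 | step 6 | 5-[2,4-bis(methoxymethoxy)phenyl]-N-methoxy-N-methyl-4-oxo-4H-pyran-2-carboxamide | CON(C)C(=O)c1cc(=O)c(-c2ccc(OCOC)cc2OCOC)co1
F4 | step 6 | 2-acetyl-5-[2,4-bis(methoxymethoxy)phenyl]-4H-pyran-4-one | CC(=O)c1cc(=O)c(-c2ccc(OCOC)cc2OCOC)co1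
F5 | step 6 | 1-{5-[2,4-bis(methoxymethoxy)phenyl]-4-oxo-4H-pyran-2-yl}-4,4,4-trifluorobutane-1,3-dione | O=C(CC(=O)C(F)(F)F)c1cc(=O)c(-c2ccc(OCOC)cc2OCOC)co1
F6 | step 10 | 3-[2,4-bis(methoxymethoxy)phenyl]-5,7-dihydroxy-6-(3-methylbut-2-en-1-yl)-4H-chromen-4-one | Oc1c(CC=C(C)C)c(O)cc2occ(-c3ccc(OCOC)cc3OCOC)c(=O)c12
F7 | step 10 | 3-[2,4-bis(methoxymethoxy)phenyl]-5-hydroxy-7-(methoxymethoxy)-6-(3-methylbut-2-en-1-yl)-4H-chromen-4-one | Oc1c(CC=C(C)C)c(OCOC)cc2occ(-c3ccc(OCOC)cc3OCOC)c(=O)c12
F8 | step 10 | 3-[2,4-bis(methoxymethoxy)phenyl]-5-methoxy-7-(methoxymethoxy)-6-(3-methylbut-2-en-1-yl)-4H-chromen-4-one | COc1c(CC=C(C)C)c(OCOC)cc2occ(-c3ccc(OCOC)cc3OCOC)c(=O)c12
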